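**Plan**

1. Retrosynthesis: the five O-benzyl groups and two bromine atoms (blocking C6 and C8 of ring A) come off last; ring C is then cut at O1–C2 and C3–C4 in one retro-[4+2] step.
2. Enabling feature: O1 and C4 are ortho substituents of ring A, so O1=C8a–C4a=C4 is an ortho-quinone methide; C2 (benzylic to the electron-rich ring B) and C3 (carrying the syringoyl oxygen) are the two carbons of a Z-enol ester.
3. Forward, two branches: the ring B alkyne and protected syringic acid give the Z-enol ester (C2=C3 with the ester already on O3); 3,5-bis(benzyloxy)phenol is formylated, brominated and reduced to the quinone methide precursor.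
4. The halves are joined and ring C is closed in one cycloaddition, in which C4–C3 forms first and O1–C2 closes the ring; hydrogenolysis then frees the five phenols and removes the bromines.
5. Stereochemistry: 2,3-cis from the Z geometry of the enol ester (suprafacial addition); absolute (2R,3R) from a chiral Brønsted acid bound to the quinone methide; no stereocenter is touched afterwards.

Key step: step 6

Remark: the target is read as the (2R,3R), 2,3-cis flavan-3-yl ester; compounds 1, 3 and 5 are taken as purchasable; the chiral acid in step 6 is whichever antipode proves to give (2R,3R).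

**Route**

Step 1
Reactants: 1 3,4-bis(benzyloxy)benzaldehyde
Product: 2 1,2-bis(benzyloxy)-4-ethynylbenzene
Conditions: dimethyl (1-diazo-2-oxopropyl)phosphonate, K2CO3, MeOH/THF, 0 °C to rt
Reagents that add atoms: dimethyl (1-diazo-2-oxopropyl)phosphonate, CC(=O)C(=[N+]=[N-])P(=O)(OC)OC
Why: Seyferth–Gilbert homologation in the Ohira–Bestmann form, in which methanolysis of the acetyl group gives the diazomethylphosphonate anion that adds to the aldehyde, loses dimethyl phosphate and N2 and rearranges to the terminal alkyne, while benzyl ethers are inert to K2CO3/MeOH.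

Step 2
Reactants: 2 1,2-bis(benzyloxy)-4-ethynylbenzene; 3 4-(benzyloxy)-3,5-dimethoxybenzoic acid
Product: 4 (Z)-2-[3,4-bis(benzyloxy)phenyl]ethenyl 4-(benzyloxy)-3,5-dimethoxybenzoate
Conditions: [RuCl2(p-cymene)]2 (1 mol%), P(4-ClC6H4)3 (3 mol%), DMAP (4 mol%), toluene, 60 °C
Reagents that add atoms: none
Why: Ruthenium-catalysed anti-Markovnikov hydro-acyloxylation of a terminal alkyne through a vinylidene complex, in which the carboxylate attacks the metal-bound carbon and protonolysis leaves aryl and acyloxy cis, so the Z-enol ester should be the kinetic product; no stereocenter forms, but this geometry is the later source of the 2,3-cis relation.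

Step 3
Reactants: 5 3,5-bis(benzyloxy)phenol
Product: 7 4,6-bis(benzyloxy)-2-hydroxybenzaldehyde, via magnesium hydroxymethylphenoxide 6 (not isolated)
Conditions: MgCl2, Et3N, (CH2O)n, MeCN, reflux; then 1 M HCl
Reagents that add atoms: paraformaldehyde (formaldehyde), C=O
Why: Magnesium-mediated ortho-formylation of a phenol (Casnati–Skattebøl reaction), in which the magnesium phenoxide is hydroxymethylated only ortho to oxygen (the two ortho positions are equivalent) and the benzylic alkoxide is oxidised by a second formaldehyde through hydride transfer.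

Step 4
Reactants: 7 4,6-bis(benzyloxy)-2-hydroxybenzaldehyde
Product: 8 4,6-bis(benzyloxy)-3,5-dibromo-2-hydroxybenzaldehyde
Conditions: NBS (2.1 equiv), MeCN, 0 °C to rt, dark
Reagents that add atoms: N-bromosuccinimide, O=C1CCC(=O)N1Br
Why: Electrophilic aromatic bromination at the only two free ring positions, each ortho or para to three oxygen donors and far more activated than any other ring, which installs the blocking groups for C6 and C8.

Step 5
Reactants: 8 4,6-bis(benzyloxy)-3,5-dibromo-2-hydroxybenzaldehyde
Product: 9 3,5-bis(benzyloxy)-2,4-dibromo-6-(hydroxymethyl)phenol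
Conditions: NaBH4, THF/MeOH, −10 °C; pH 7 buffer
Reagents that add atoms: none
Why: Borohydride reduction of the aldehyde to the ortho-hydroxybenzyl alcohol, with low temperature and neutral work-up chosen to avoid early loss of water to the quinone methide, and with aryl bromides and benzyl ethers untouched.

Step 6
Reactants: 9 3,5-bis(benzyloxy)-2,4-dibromo-6-(hydroxymethyl)phenol; 4 (Z)-2-[3,4-bis(benzyloxy)phenyl]ethenyl 4-(benzyloxy)-3,5-dimethoxybenzoate
Product: 11 (2R,3R)-5,7-bis(benzyloxy)-2-[3,4-bis(benzyloxy)phenyl]-6,8-dibromo-3,4-dihydro-2H-chromen-3-yl 4-(benzyloxy)-3,5-dimethoxybenzoate, via ortho-quinone methide 10 (not isolated)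
Conditions: 3,3'-bis(2,4,6-triisopropylphenyl)-1,1'-binaphthalene-2,2'-diyl N-(trifluoromethanesulfonyl)phosphoramide (5 mol%, the antipode that gives 2R,3R), 4 Å MS, toluene, −20 °C, slow addition of 9 to 4 (1.5 equiv)
Reagents that add atoms: none
Why: Proposed new method: the chiral acid ionises the benzylic alcohol of 9 (water goes to the sieves) to the ortho-quinone methide 10, which stays hydrogen-bonded through O1 to the chiral phosphoramide anion, and the Z-enol ester 4 adds across O1=C8a–C4a=C4 in an inverse-electron-demand oxa-Diels–Alder reaction whose asynchronous transition state forms C4–C3 first and closes the ring with O1–C2. The closest known reaction type is the [4+2] cycloaddition of in situ ortho-quinone methides with styrenes under chiral phosphoric acid or N-sulfonylphosphoramide catalysis, together with the thermal, geometry-retaining cycloaddition of ortho-quinone methides with 1,2-disubstituted styrenes; new here are a methide without a substituent on C4 and an enol ester as the 2π partner. Ring C is the only ring closed, in a suprafacial [4π+2π] mode that makes the C–C and the C–O bond in one step. C2 and C3 are created together: their cis relation follows from the Z geometry of 4 because both bonds form on one face of the alkene, and the absolute (2R,3R) sense is to come from the chiral anion covering one face of the bound methide while ring B takes the endo position over ring A, the two elements that control the known styrene case. The step needs regioselectivity (O1 to the aryl-bearing carbon), secured by the 3,4-bis(benzyloxy)phenyl group that stabilises developing positive charge at C2 far better than the acyloxy group could at C3, and chemoselectivity against Friedel–Crafts attack of the methide on ring A, secured by the bromines at C6 and C8 and by slow addition of 9. A concerted course, needed to keep the cis relation, is favoured by the non-polar solvent, the low temperature and the contact ion pair.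

Step 7
Reactants: 11 (2R,3R)-5,7-bis(benzyloxy)-2-[3,4-bis(benzyloxy)phenyl]-6,8-dibromo-3,4-dihydro-2H-chromen-3-yl 4-(benzyloxy)-3,5-dimethoxybenzoate
Product: 12 (2R,3R)-2-(3,4-dihydroxyphenyl)-5,7-dihydroxy-3,4-dihydro-2H-chromen-3-yl 4-hydroxy-3,5-dimethoxybenzoate
Conditions: H2 (1 atm), Pd(OH)2/C, NaOAc, THF/MeOH, rt
Reagents that add atoms: none
Why: Catalytic hydrogenolysis should cleave the five benzyl ethers and, with acetate as acid scavenger, the two aryl C–Br bonds, while the aryl ester and the C2–O1 ether of the flavan are expected to survive these neutral conditions as they do in hydrogenolyses of benzylated flavan-3-yl esters, and no stereocenter is touched.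

**Compound list**

1 | 3,4-bis(benzyloxy)benzaldehyde | O=Cc1ccc(OCc2ccccc2)c(OCc2ccccc2)c1 | starting material
2 | 1,2-bis(benzyloxy)-4-ethynylbenzene | C#Cc1ccc(OCc2ccccc2)c(OCc2ccccc2)c1 | intermediate
3 | 4-(benzyloxy)-3,5-dimethoxybenzoic acid | COc1cc(C(=O)O)cc(OC)c1OCc1ccccc1 | starting material
4 | (Z)-2-[3,4-bis(benzyloxy)phenyl]ethenyl 4-(benzyloxy)-3,5-dimethoxybenzoate | COc1cc(C(=O)O/C=C\c2ccc(OCc3ccccc3)c(OCc3ccccc3)c2)cc(OC)c1OCc1ccccc1 | intermediate
5 | 3,5-bis(benzyloxy)phenol | Oc1cc(OCc2ccccc2)cc(OCc2ccccc2)c1 | starting material
6 | 3,5-bis(benzyloxy)-2-(hydroxymethyl)phenol, present as its magnesium phenoxide | OCc1c(O)cc(OCc2ccccc2)cc1OCc1ccccc1 | intermediate (not isolated)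
7 | 4,6-bis(benzyloxy)-2-hydroxybenzaldehyde | O=Cc1c(O)cc(OCc2ccccc2)cc1OCc1ccccc1 | intermediate
8 | 4,6-bis(benzyloxy)-3,5-dibromo-2-hydroxybenzaldehyde | O=Cc1c(O)c(Br)c(OCc2ccccc2)c(Br)c1OCc1ccccc1 | intermediate
9 | 3,5-bis(benzyloxy)-2,4-dibromo-6-(hydroxymethyl)phenol | OCc1c(O)c(Br)c(OCc2ccccc2)c(Br)c1OCc1ccccc1 | intermediate
10 | 3,5-bis(benzyloxy)-2,4-dibromo-6-methylidenecyclohexa-2,4-dien-1-one (ortho-quinone methide) | C=C1C(=O)C(Br)=C(OCc2ccccc2)C(Br)=C1OCc1ccccc1 | intermediate (not isolated)
11 | (2R,3R)-5,7-bis(benzyloxy)-2-[3,4-bis(benzyloxy)phenyl]-6,8-dibromo-3,4-dihydro-2H-chromen-3-yl 4-(benzyloxy)-3,5-dimethoxybenzoate | COc1cc(C(=O)O[C@@H]2Cc3c(OCc4ccccc4)c(Br)c(OCc4ccccc4)c(Br)c3O[C@@H]2c2ccc(OCc3ccccc3)c(OCc3ccccc3)c2)cc(OC)c1OCc1ccccc1 | intermediate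
12 | (2R,3R)-2-(3,4-dihydroxyphenyl)-5,7-dihydroxy-3,4-dihydro-2H-chromen-3-yl 4-hydroxy-3,5-dimethoxybenzoate | COc1cc(C(=O)O[C@@H]2Cc3c(O)cc(O)cc3O[C@@H]2c2ccc(O)c(O)c2)cc(OC)c1O | target

**Step count**

Total: 7 steps (steps 1–2 for the ring B/ester half, steps 3–5 for the ring A half, steps 6–7 after convergence). Longest linear sequence: 5 steps (3, 4, 5, 6, 7).

**Steps most likely to fail**

Step 6 (Proposed new method). Three processes may defeat it: weak discrimination between the two faces of a methide that has no substituent on C4, which would lower the enantiomeric purity; a stepwise cationic addition in which rotation about C2–C3, or capture of the C2 cation by the neighbouring ester carbonyl, precedes ring closure and erodes the cis relation; and self-condensation of the methide. The fallback uses known chemistry and sets out from 9 and 4. They are heated without acid in xylene at about 130 °C, so that 9 loses water thermally to 10, which adds 4 in the concerted, geometry-retaining cycloaddition known for ortho-hydroxybenzyl alcohols and styrene-type alkenes. This should give the racemic cis adduct, that is 11 together with (2S,3S)-5,7-bis(benzyloxy)-2-[3,4-bis(benzyloxy)phenyl]-6,8-dibromo-3,4-dihydro-2H-chromen-3-yl 4-(benzyloxy)-3,5-dimethoxybenzoate F1. Preparative supercritical-fluid chromatography on an amylose tris(3,5-dimethylphenylcarbamate) phase removes F1 and returns to the route at 11.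

Step 7. The risks are stalled debromination through poisoning of the catalyst by bromide, over-reduction with hydrogenolysis of the benzylic C2–O1 bond, and air oxidation of the free pentaphenol during work-up. The fallback sets out from 11 and separates the two reductions. Homogeneous hydrodebromination with Pd(PPh3)4 and HCO2Na in DMF at 80 °C (oxidative addition of zerovalent palladium into the C–Br bonds, formate as hydride source) should give (2R,3R)-5,7-bis(benzyloxy)-2-[3,4-bis(benzyloxy)phenyl]-3,4-dihydro-2H-chromen-3-yl 4-(benzyloxy)-3,5-dimethoxybenzoate F2. Its benzyl ethers are then removed by transfer hydrogenolysis (Pd(OH)2/C, cyclohexa-1,4-diene, EtOAc/MeOH, rt) in a halide-free and base-free medium, which returns to the route at 12.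

Step 2. The risks are Markovnikov addition to the 1-arylvinyl ester, erosion of the Z geometry by isomerisation on the metal, and oligomerisation of the electron-rich alkyne. The fallback sets out from aldehyde 1 and builds the alkene geometry first. Stork–Zhao olefination ((iodomethyl)triphenylphosphonium iodide, NaN(SiMe3)2, THF/DMPU, −78 °C) should give 1,2-bis(benzyloxy)-4-[(Z)-2-iodoethenyl]benzene F3. Ullmann-type C–O coupling of F3 with acid 3 (CuI, 1,10-phenanthroline, Cs2CO3, toluene, 90 °C), which keeps the alkene geometry, returns to the route at 4.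

**Further compounds**

F1 | step 6 | (2S,3S)-5,7-bis(benzyloxy)-2-[3,4-bis(benzyloxy)phenyl]-6,8-dibromo-3,4-dihydro-2H-chromen-3-yl 4-(benzyloxy)-3,5-dimethoxybenzoate | COc1cc(C(=O)O[C@H]2Cc3c(OCc4ccccc4)c(Br)c(OCc4ccccc4)c(Br)c3O[C@H]2c2ccc(OCc3ccccc3)c(OCc3ccccc3)c2)cc(OC)c1OCc1ccccc1
F2 | step 7 | (2R,3R)-5,7-bis(benzyloxy)-2-[3,4-bis(benzyloxy)phenyl]-3,4-dihydro-2H-chromen-3-yl 4-(benzyloxy)-3,5-dimethoxybenzoate | COc1cc(C(=O)O[C@@H]2Cc3c(OCc4ccccc4)cc(OCc4ccccc4)cc3O[C@@H]2c2ccc(OCc3ccccc3)c(OCc3ccccc3)c2)cc(OC)c1OCc1ccccc1
F3 | step 2 | 1,2-bis(benzyloxy)-4-[(Z)-2-iodoethenyl]benzene | I/C=C\c1ccc(OCc2ccccc2)c(OCc2ccccc2)c1
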